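**Retrosynthetic overview**

1. Rings: A = benzene ring with CH3, OH and COOH; B = fully substituted benzene ring; C = seven-membered ester/ether ring joining A and B; D = five-membered lactone on B. Order of formation: A and B are dressed separately, then ring C, then ring D, then deprotection.
2. Ring D is cut last. It is one CO2 unit held between a ring B carbon and the CH2 on the neighbouring ring B carbon: an ortho-(chloromethyl)aryl iodide becomes the arylmagnesium, takes up CO2 (aryl–C(=O) bond), and the carboxylate closes on CH2Cl (CH2–O bond).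
3. Enabling feature: the lactone carbonyl carbon sits on the one ring B carbon flanked by the phenol-oxygen carbon (masked as a ketal oxygen that chelates magnesium) and by the carbon bearing the SN2-active benzylic CH2. Aryl nucleophile and benzylic electrophile are ortho, so CO2 supplies the missing C and O of ring D in a (3+2) annulation.
4. Ring C: ester between the ring A acid and the ring B phenol, then intramolecular Ullmann ether closure. Twofold iodination of the ring B phenol supplies both the iodide for the ether and the iodide for CO2 uptake.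
5. Ring B comes from 3,5-dihydroxybenzyl alcohol (directed ortho metalation/formylation between the oxygens; a saligenin acetonide tells the two phenols apart and masks the later CH2OH/OH pair). Ring A comes from 2,6-dihydroxy-4-methylbenzoic acid (formylation, benzylation, Pinnick oxidation).

Key step: step 16

Remark: conneotricone has no stereocentre, so no step has to set or keep a configuration.

**Route**

Step 1
Reactants: 1 3,5-dihydroxybenzyl alcohol
Product: 2 [3,5-bis(methoxymethoxy)phenyl]methanol
Conditions: MOMCl (2.2 equiv), K2CO3, acetone, 0 °C to rt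
Reagents that add atoms: chloromethyl methyl ether, COCCl
Why: Williamson-type O-alkylation; K2CO3 deprotonates only the two phenols, so both phenoxides are capped and the primary alcohol stays free.

Step 2
Reactants: 2 [3,5-bis(methoxymethoxy)phenyl]methanol
Product: 3 {[3,5-bis(methoxymethoxy)benzyl]oxy}triisopropylsilane
Conditions: TIPSCl (1.1 equiv), imidazole (2.5 equiv), DMF, rt
Reagents that add atoms: triisopropylsilyl chloride, CC(C)[Si](Cl)(C(C)C)C(C)C
Why: Imidazole-promoted silylation of the primary alcohol gives a bulky, non-coordinating silyl ether that tolerates n-BuLi and keeps the later lithiation away from the carbons next to the CH2O group.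

Step 3
Reactants: 3 {[3,5-bis(methoxymethoxy)benzyl]oxy}triisopropylsilane
Product: 5 2,6-bis(methoxymethoxy)-4-{[(triisopropylsilyl)oxy]methyl}benzaldehyde, via aryllithium 4 (not isolated)
Conditions: n-BuLi (1.2 equiv), TMEDA, THF, 0 °C, 1 h; DMF, 0 °C to rt; H2O
Reagents that add atoms: N,N-dimethylformamide, CN(C)C=O; n-butyllithium, [Li]CCCC (lithium of 4 only)
Why: Directed ortho metalation; the carbon between the two OMOM groups is lithiated under cooperative coordination and the aryllithium is formylated by DMF.

Step 4
Reactants: 5 2,6-bis(methoxymethoxy)-4-{[(triisopropylsilyl)oxy]methyl}benzaldehyde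
Product: 6 2,6-dihydroxy-4-{[(triisopropylsilyl)oxy]methyl}benzaldehyde
Conditions: NaHSO4·SiO2, CH2Cl2, rt
Reagents that add atoms: none
Why: Mild Brønsted-acid hydrolysis of the two aryl MOM acetals, which are activated by the ortho formyl group, while the primary TIPS ether survives.

Step 5
Reactants: 6 2,6-dihydroxy-4-{[(triisopropylsilyl)oxy]methyl}benzaldehyde
Product: 7 2-(hydroxymethyl)-5-{[(triisopropylsilyl)oxy]methyl}benzene-1,3-diol
Conditions: NaBH4, THF/MeOH, 0 °C; crude triol used at once
Reagents that add atoms: none
Why: Borohydride reduction of the aldehyde to the benzylic alcohol; the silyl ether and phenols are untouched.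

Step 6
Reactants: 7 2-(hydroxymethyl)-5-{[(triisopropylsilyl)oxy]methyl}benzene-1,3-diol
Product: 8 2,2-dimethyl-7-{[(triisopropylsilyl)oxy]methyl}-4H-1,3-benzodioxin-5-ol
Conditions: 2,2-dimethoxypropane, PPTS (5 mol%), acetone, rt
Reagents that add atoms: 2,2-dimethoxypropane, COC(C)(C)OC
Why: Acid-catalysed transketalisation closes the six-membered 1,3-dioxine between CH2OH and one of the two equivalent phenols, which masks the later CH2OH/OH pair and leaves exactly one phenol free.

Step 7
Reactants: 8 2,2-dimethyl-7-{[(triisopropylsilyl)oxy]methyl}-4H-1,3-benzodioxin-5-ol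
Product: 9 6,8-diiodo-2,2-dimethyl-7-{[(triisopropylsilyl)oxy]methyl}-4H-1,3-benzodioxin-5-ol
Conditions: NIS (2.2 equiv), MeCN, 0 °C to rt, dark
Reagents that add atoms: N-iodosuccinimide, O=C1CCC(=O)N1I
Why: Electrophilic aromatic iodination; each of the two free ring carbons is ortho or para to the free phenol and to the ketal oxygen, so twofold iodination is the only outcome and no regiochemical choice arises.

Step 8
Reactants: 10 2,6-dihydroxy-4-methylbenzoic acid
Product: 11 benzyl 2,6-dihydroxy-4-methylbenzoate
Conditions: BnBr (1.05 equiv), KHCO3, DMF, rt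
Reagents that add atoms: benzyl bromide, BrCc1ccccc1
Why: SN2 O-alkylation of the carboxylate; KHCO3 deprotonates only the acid and the chelated phenols stay free.

Step 9
Reactants: 11 benzyl 2,6-dihydroxy-4-methylbenzoate
Product: 13 benzyl 3-formyl-2,6-dihydroxy-4-methylbenzoate, via iminium chloride 12 (not isolated)
Conditions: POCl3 (1.5 equiv), DMF (3 equiv), MeCN, 0 °C to rt; then H2O, 50 °C
Reagents that add atoms: N,N-dimethylformamide, CN(C)C=O; water, O; phosphoryl chloride, ClP(Cl)(Cl)=O (chloride of 12 only)
Why: Vilsmeier–Haack formylation; the two free ring positions are equivalent by symmetry and each is ortho to one phenol and para to the other.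

Step 10
Reactants: 13 benzyl 3-formyl-2,6-dihydroxy-4-methylbenzoate
Product: 14 benzyl 6-(benzyloxy)-3-formyl-2-hydroxy-4-methylbenzoate
Conditions: BnBr (1.05 equiv), K2CO3 (1.1 equiv), DMF, rt
Reagents that add atoms: benzyl bromide, BrCc1ccccc1
Why: Williamson ether synthesis, selective for the phenol para to the formyl group (more acidic, one free ortho side) over the phenol locked by chelation between aldehyde and ester.

Step 11
Reactants: 14 benzyl 6-(benzyloxy)-3-formyl-2-hydroxy-4-methylbenzoate
Product: 15 4-(benzyloxy)-3-[(benzyloxy)carbonyl]-2-hydroxy-6-methylbenzoic acid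
Conditions: NaClO2, NaH2PO4, 2-methyl-2-butene, t-BuOH/THF/H2O, rt
Reagents that add atoms: sodium chlorite, [Na+].[O-]Cl=O
Why: Pinnick oxidation of the aldehyde to the acid with 2-methyl-2-butene as hypochlorite scavenger; the benzyl groups and the chelated phenol are inert.

Step 12
Reactants: 15 4-(benzyloxy)-3-[(benzyloxy)carbonyl]-2-hydroxy-6-methylbenzoic acid; 9 6,8-diiodo-2,2-dimethyl-7-{[(triisopropylsilyl)oxy]methyl}-4H-1,3-benzodioxin-5-ol
Product: 16 depside: 1-benzyl 3-[6,8-diiodo-2,2-dimethyl-7-(triisopropylsilyloxymethyl)-4H-1,3-benzodioxin-5-yl] 6-(benzyloxy)-2-hydroxy-4-methylbenzene-1,3-dicarboxylate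
Conditions: DCC (1.2 equiv), DMAP (0.2 equiv), CH2Cl2, 0 °C to rt
Reagents that add atoms: none
Why: Steglich esterification; the only competent nucleophile is the ring B phenol, since the ring A phenol is chelated between two carbonyl groups.

Step 13
Reactants: 16 depside
Product: 17 silyloxymethyl iodo depsidone (ring C closed; full description in the compound list)
Conditions: CuI (20 mol%), picolinic acid (40 mol%), K3PO4 (2 equiv), DMSO (0.01 M), 80 °C
Reagents that add atoms: none
Why: Intramolecular Ullmann-type C–O coupling; the ring A phenoxide can reach only the iodide ortho to the ester oxygen, so ring C closes as a seven-membered ring and the second iodide stays.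

Step 14
Reactants: 17 silyloxymethyl iodo depsidone
Product: 18 hydroxymethyl iodo depsidone
Conditions: HF·pyridine, pyridine, THF, 0 °C to rt
Reagents that add atoms: none
Why: Fluoride-driven cleavage of the Si–O bond under pyridine buffering, which spares the ketal, both esters and the aryl iodide.

Step 15
Reactants: 18 hydroxymethyl iodo depsidone
Product: 20 chloromethyl iodo depsidone, via mesylate 19 (not isolated)
Conditions: MsCl, Et3N, CH2Cl2, 0 °C; then LiCl, DMF, rt
Reagents that add atoms: lithium chloride, [Li+].[Cl-]; methanesulfonyl chloride, CS(Cl)(=O)=O (mesyl group of 19 only)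
Why: Mesylation followed by SN2 displacement with chloride gives the benzylic chloride under non-acidic conditions that keep the ketal.

Step 16
Reactants: 20 chloromethyl iodo depsidone
Product: 23 protected conneotricone (benzyl ether/benzyl ester/acetonide; ring D closed), via arylmagnesium chloride 21 (not isolated), via chloromagnesium carboxylate 22 (not isolated)
Conditions: i-PrMgCl·LiCl (1.1 equiv), THF, −30 °C, 1 h; CO2 (1 atm, dried), −30 °C to rt; then DMPU, 45 °C
Reagents that add atoms: carbon dioxide, O=C=O; isopropylmagnesium chloride–lithium chloride, CC(C)[Mg]Cl.[Li+].[Cl-] (magnesium of 21 and 22 only)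
Why: Iodine–magnesium exchange with the LiCl-activated Grignard reagent converts the aryl iodide into arylmagnesium 21, which is held by the ortho ketal oxygen and adds to CO2 to make the aryl–C(=O) bond of carboxylate 22; the carboxylate oxygen then displaces the ortho benzylic chloride and makes the CH2–O bond, so CO2 delivers two ring atoms of ring D in one flask. The closest known reaction type is the preparation of ortho-(chloromethyl)arylmagnesium halides by iodine–magnesium exchange and their trapping with electrophiles followed by ring closure on CH2Cl, together with the carboxylation of functionalised aryl Grignard reagents. Ring D closes in a 5-exo-tet SN2 step at the benzylic carbon, and no stereocentre is formed. The step needs chemoselectivity (exchange and CO2 capture faster than attack on the two ester carbonyls or on CH2Cl); this should be secured by the low temperature, by the fast exchange of an iodide flanked by a chelating oxygen, and by the two ortho substituents that shield both the ring C lactone carbonyl and the benzyl ester carbonyl. Regiochemistry is fixed because this iodide is the only one left after step 13, and the intramolecular five-ring closure should outrun any intermolecular alkylation.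

Step 17
Reactants: 23 protected conneotricone
Product: 24 conneotricone acetonide
Conditions: H2 (1 atm), 10% Pd/C, EtOAc/THF, rt
Reagents that add atoms: none
Why: Palladium-catalysed hydrogenolysis should remove the benzyl ether and the benzyl ester at 1 atm before the slower benzylic C–O bonds of the lactone and the ketal are touched.

Step 18
Reactants: 24 conneotricone acetonide
Product: 25 conneotricone
Conditions: AcOH/H2O (4:1), 45 °C
Reagents that add atoms: none
Why: Acid-catalysed ketal hydrolysis under weakly acidic aqueous conditions that both lactone rings and the hydroxymethyl phenol should tolerate.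

**Compound list**

1 | 3,5-dihydroxybenzyl alcohol | OCc1cc(O)cc(O)c1 | starting material
2 | [3,5-bis(methoxymethoxy)phenyl]methanol | COCOc1cc(CO)cc(OCOC)c1 | intermediate
3 | {[3,5-bis(methoxymethoxy)benzyl]oxy}triisopropylsilane | COCOc1cc(CO[Si](C(C)C)(C(C)C)C(C)C)cc(OCOC)c1 | intermediate
4 | aryllithium: 2,6-bis(methoxymethoxy)-4-(triisopropylsilyloxymethyl)phenyllithium | [Li]c1c(OCOC)cc(CO[Si](C(C)C)(C(C)C)C(C)C)cc1OCOC | intermediate
5 | 2,6-bis(methoxymethoxy)-4-{[(triisopropylsilyl)oxy]methyl}benzaldehyde | O=Cc1c(OCOC)cc(CO[Si](C(C)C)(C(C)C)C(C)C)cc1OCOC | intermediate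
6 | 2,6-dihydroxy-4-{[(triisopropylsilyl)oxy]methyl}benzaldehyde | O=Cc1c(O)cc(CO[Si](C(C)C)(C(C)C)C(C)C)cc1O | intermediate
7 | 2-(hydroxymethyl)-5-{[(triisopropylsilyl)oxy]methyl}benzene-1,3-diol | OCc1c(O)cc(CO[Si](C(C)C)(C(C)C)C(C)C)cc1O | intermediate
8 | 2,2-dimethyl-7-{[(triisopropylsilyl)oxy]methyl}-4H-1,3-benzodioxin-5-ol | CC1(C)OCc2c(O)cc(CO[Si](C(C)C)(C(C)C)C(C)C)cc2O1 | intermediate
9 | 6,8-diiodo-2,2-dimethyl-7-{[(triisopropylsilyl)oxy]methyl}-4H-1,3-benzodioxin-5-ol | CC1(C)OCc2c(O)c(I)c(CO[Si](C(C)C)(C(C)C)C(C)C)c(I)c2O1 | intermediate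
10 | 2,6-dihydroxy-4-methylbenzoic acid | Cc1cc(O)c(C(=O)O)c(O)c1 | starting material
11 | benzyl 2,6-dihydroxy-4-methylbenzoate | Cc1cc(O)c(C(=O)OCc2ccccc2)c(O)c1 | intermediate
12 | iminium chloride: N-{[3-(benzyloxycarbonyl)-2,4-dihydroxy-6-methylphenyl]methylidene}-N-methylmethanaminium chloride | Cc1cc(O)c(C(=O)OCc2ccccc2)c(O)c1C=[N+](C)C.[Cl-] | intermediate
13 | benzyl 3-formyl-2,6-dihydroxy-4-methylbenzoate | Cc1cc(O)c(C(=O)OCc2ccccc2)c(O)c1C=O | intermediate
14 | benzyl 6-(benzyloxy)-3-formyl-2-hydroxy-4-methylbenzoate | Cc1cc(OCc2ccccc2)c(C(=O)OCc3ccccc3)c(O)c1C=O | intermediate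
15 | 4-(benzyloxy)-3-[(benzyloxy)carbonyl]-2-hydroxy-6-methylbenzoic acid | Cc1cc(OCc2ccccc2)c(C(=O)OCc3ccccc3)c(O)c1C(=O)O | intermediate
16 | depside: aryl ester of acid 15 with phenol 9 (ring A keeps its free, chelated phenol; ring B keeps both iodides) | Cc1cc(OCc2ccccc2)c(C(=O)OCc3ccccc3)c(O)c1C(=O)Oc4c(I)c(CO[Si](C(C)C)(C(C)C)C(C)C)c(I)c5OC(C)(C)OCc45 | intermediate
17 | silyloxymethyl iodo depsidone: dibenzo[b,e][1,4]dioxepin-11-one core; ring A carries CH3 (ortho to the lactone carbonyl), OCH2Ph and CO2CH2Ph (next to the ether oxygen); ring B carries, from the ester-oxygen carbon round to the ether-oxygen carbon, the acetonide CH2, the acetonide oxygen, iodine and CH2OSi(i-Pr)3 | Cc1cc(OCc2ccccc2)c(C(=O)OCc3ccccc3)c4c1C(=O)Oc5c(O4)c(CO[Si](C(C)C)(C(C)C)C(C)C)c(I)c6OC(C)(C)OCc56 | intermediate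
18 | hydroxymethyl iodo depsidone: as 17 with CH2OH in place of CH2OSi(i-Pr)3 | Cc1cc(OCc2ccccc2)c(C(=O)OCc3ccccc3)c4c1C(=O)Oc5c(O4)c(CO)c(I)c6OC(C)(C)OCc56 | intermediate
19 | mesylate: as 18 with CH2OSO2CH3 | Cc1cc(OCc2ccccc2)c(C(=O)OCc3ccccc3)c4c1C(=O)Oc5c(O4)c(COS(C)(=O)=O)c(I)c6OC(C)(C)OCc56 | intermediate
20 | chloromethyl iodo depsidone: as 18 with CH2Cl | Cc1cc(OCc2ccccc2)c(C(=O)OCc3ccccc3)c4c1C(=O)Oc5c(O4)c(CCl)c(I)c6OC(C)(C)OCc56 | intermediate
21 | arylmagnesium chloride: as 20 with MgCl in place of iodine | Cc1cc(OCc2ccccc2)c(C(=O)OCc3ccccc3)c4c1C(=O)Oc5c(O4)c(CCl)c([Mg]Cl)c6OC(C)(C)OCc56 | intermediate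
22 | chloromagnesium carboxylate: as 20 with CO2MgCl in place of iodine | Cc1cc(OCc2ccccc2)c(C(=O)OCc3ccccc3)c4c1C(=O)Oc5c(O4)c(CCl)c(C(=O)O[Mg]Cl)c6OC(C)(C)OCc56 | intermediate
23 | protected conneotricone: target skeleton with rings A–D; ring A OH as benzyl ether, ring A COOH as benzyl ester, ring B OH and CH2OH tied as the acetonide (2,2-dimethyl-4H-1,3-dioxine) | Cc1cc(OCc2ccccc2)c(C(=O)OCc3ccccc3)c4c1C(=O)Oc5c(O4)c6COC(=O)c6c7OC(C)(C)OCc57 | intermediate
24 | conneotricone acetonide: as 23 with free ring A OH and COOH | Cc1cc(O)c(C(=O)O)c2c1C(=O)Oc3c(O2)c4COC(=O)c4c5OC(C)(C)OCc35 | intermediate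
25 | conneotricone | Cc1cc(O)c(C(=O)O)c2c1C(=O)Oc1c(CO)c(O)c3c(c1O2)COC3=O | target

**Step count and risks**

Total steps: 18. Longest linear sequence: 14 (steps 1–7, then 12–18); the ring A branch (steps 8–11) joins at step 12.

Steps most likely to fail:

Step 16. The Grignard reagent or the arylmagnesium could add to an ester carbonyl, couple at the benzylic chloride, or be protonated before CO2 capture; the magnesium carboxylate could also alkylate slowly. Fallback: ring D would be closed one stage earlier from iodo alcohol 18 by palladium-catalysed carbonylative lactonisation (CO 1 atm, Pd(OAc)2, 1,1'-bis(diphenylphosphino)ferrocene, Et3N, DMF, 70 °C). Zerovalent palladium inserts into the C–I bond, CO inserts, and the neighbouring CH2OH captures the acyl palladium. This sets out from 18 and comes back to the route at 23, without the chloride; no new compound is made on the way.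

Step 13. The phenoxide chelated between two carbonyls may engage copper too slowly, so that base-induced cleavage of the depside ester, loss of the second iodide by reduction, or intermolecular coupling take over. Fallback: the C–O bond would be made through a different metal and mechanism, by oxidative addition of zerovalent palladium into the C–I bond ortho to the ester oxygen and C–O reductive elimination from a bulky biarylphosphine complex (Pd(OAc)2, 2-di-tert-butylphosphino-2',4',6'-triisopropylbiphenyl, K3PO4, toluene, 100 °C, high dilution). This sets out from 16 and comes back at 17; no new compound is made on the way.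

Step 12. Acylation of the doubly ortho-substituted iodophenol may be slow, so that the activated acid rearranges to the N-acylurea or oligomerises. Fallback: the acid would be delivered as a cyclic acyl donor. Acid 15 is condensed with acetone (trifluoroacetic anhydride, trifluoroacetic acid, acetone, 0 °C to rt) to benzyl 7-(benzyloxy)-2,2,5-trimethyl-4-oxo-4H-1,3-benzodioxine-8-carboxylate F1. The caesium phenoxide of 9 (Cs2CO3, DMF, 60 °C) then opens the dioxinone at its carbonyl with loss of acetone; the ring A phenoxide released is the better leaving group, which should drive the transacylation. This sets out from 15 (with 9) and comes back at 16.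

**Further compounds**

F0 | step 16 | none | none
F0 | step 13 | none | none
F1 | step 12 | benzyl 7-(benzyloxy)-2,2,5-trimethyl-4-oxo-4H-1,3-benzodioxine-8-carboxylate | Cc1cc(OCc2ccccc2)c(C(=O)OCc3ccccc3)c4OC(C)(C)OC(=O)c14
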